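A direct plan would make the C1' carbinol by asymmetric addition of 4-ethynylanisole to 3,4-dimethoxybenzaldehyde, silylate and semihydrogenate it to the (Z)-allylic silyl ether A1, add dichloroketene to A1 to give the cyclobutanone A2, and enlarge the ring by Baeyer–Villiger oxidation to the lactone A3.
It would then move the oxygen from C2 to C3 of the oxolane: dechlorination, reduction to the lactol, dehydration to the dihydrofuran A4, hydroboration to the trans alcohol A5, oxidation to the ketone A6, reduction with LiBH(s-Bu)3 and desilylation.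
Weak point 1, the ketene cycloaddition to A1: two ring stereocentres would depend on the facial bias of one acyclic allylic centre, argued only by analogy to osmylation, while a doubly activated benzylic silyl ether meets ZnCl2.
Weak point 2, the stretch from A3 to A6: six operations that make no skeletal bond and only transpose one oxygen.
Weak point 3, the C3 centre: hydroboration of A4 would set it wrongly (A5), so it would be repaired by oxidation and reduction through A6, an α-aryl ketone that can epimerise at C4 to the trans series before the hydride arrives.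

**Retrosynthetic overview**
Numbering: oxolane O1, C2 (CH2), C3 (OH), C4 (4-methoxyphenyl), C5; C1' is the exocyclic carbinol carbon.
The anti C1'–OH/C5–O1 pair is the retron of an (E)-styrene epoxide opened with inversion at C5 by the C2 hydroxyl (5-exo); cutting the C5=C1' alkene by cross-metathesis then leaves (2S,3R)-3-(4-methoxyphenyl)pent-4-ene-1,2-diol.
In that diol the vicinal C3(OH)/C4(aryl) pair of the ring is the retron of an α-oxygenated aldehyde allylated by a 1-arylallyl cation: the C3–C4 bond and both centres come from one iridium/amine dual-catalytic allylation of silyloxyacetaldehyde with racemic 1-(4-methoxyphenyl)prop-2-en-1-ol.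
Order: C3 and C4 are set as a pair by two catalysts (key step), then C5 and C1' as a pair by one epoxidation, and the only ring, the oxolane, closes in the last step.
The C3 oxygen enters with its final oxidation state and configuration, so there is no carbonyl transposition, no repair of C3, no α-aryl ketone and no cycloaddition to an acyclic allylic ether; one silyl ether is the only protecting group.

Key step: step 2

Assumption: the (R)-enantiomer of the phosphoramidite–olefin ligand is taken as the one that gives the (3R) aryl-bearing centre in step 2; the two catalysts control their centres independently, so a reversed sense would be met with the mirror-image ligand and the same amine.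

Step 1
Reactants: 1 4-methoxybenzaldehyde; 2 vinylmagnesium bromide
Product: 3 rac-1-(4-methoxyphenyl)prop-2-en-1-ol
Conditions: THF, 0 °C; aq NH4Cl
Reagents that add atoms: none
Why: Grignard 1,2-addition to an aromatic aldehyde; the carbinol centre is left racemic on purpose, because step 2 ionises it and both enantiomers converge on one allyl–iridium intermediate.

Step 2
Reactants: 3 rac-1-(4-methoxyphenyl)prop-2-en-1-ol; 4 (tert-butyldimethylsilyloxy)acetaldehyde
Product: 7 (2S,3R)-2-[(tert-butyldimethylsilyl)oxy]-3-(4-methoxyphenyl)pent-4-en-1-ol, via enamine 5 (not isolated), via aldehyde 6 (not isolated)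
Conditions: 4 (3 equiv), [Ir(cod)Cl]2 (3 mol %), (R)-phosphoramidite–olefin ligand [(R)-5-(dinaphtho[2,1-d:1',2'-f][1,3,2]dioxaphosphepin-4-yl)-5H-dibenzo[b,f]azepine, 12 mol %], (R)-2-{bis[3,5-bis(trifluoromethyl)phenyl][(trimethylsilyl)oxy]methyl}pyrrolidine (15 mol %), (MeO)2P(O)OH, ClCH2CH2Cl, rt; then NaBH4, MeOH, 0 °C
Reagents that add atoms: none
Why: Acid-promoted ionisation of either enantiomer of 3 on the chiral iridium complex gives one allyl–iridium cation, which the E-enamine 5 (from 4 and the secondary amine) attacks at its aryl-bearing terminus to form the C2–C3 bond of the pentenal (C3–C4 of the oxolane); hydrolysis releases 6 and both catalysts, and NaBH4 reduces 6 in the same flask before it can epimerise. The closest known reaction type is the stereodivergent iridium/amine dual-catalytic α-allylation of linear aldehydes and of O-protected α-hydroxyacetaldehydes with racemic aryl vinyl carbinols. No ring is closed. The aryl-bearing centre (3R, C4 of the target) is set by the iridium ligand, which fixes the face of the allyl unit that is attacked, and the oxygen-bearing centre (2S, C3 of the target) by the amine, whose bulky diaryl(silyloxy)methyl group shields one face of the enamine (the (R)-amine leaves open the face that gives 2S); the two act independently, so the anti pair is chosen by the pairing of catalyst enantiomers. The step needs branched over linear regioselectivity, which the iridium catalyst and the cation-stabilising 4-methoxyphenyl group should secure, and it needs the silyl ether to survive, which the weakly acidic promoter allows.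

Step 3
Reactants: 7 (2S,3R)-2-[(tert-butyldimethylsilyl)oxy]-3-(4-methoxyphenyl)pent-4-en-1-ol
Product: 8 (2S,3R)-3-(4-methoxyphenyl)pent-4-ene-1,2-diol
Conditions: Bu4NF, THF, 0 °C to rt
Reagents that add atoms: none
Why: Fluoride-induced cleavage of the silyl ether, driven by the Si–F bond; no stereocentre is touched, and a possible 1,2-silyl shift in 7 is without consequence because both silyl ethers give 8.

Step 4
Reactants: 8 (2S,3R)-3-(4-methoxyphenyl)pent-4-ene-1,2-diol; 9 3,4-dimethoxystyrene
Product: 10 (2S,3R,4E)-5-(3,4-dimethoxyphenyl)-3-(4-methoxyphenyl)pent-4-ene-1,2-diol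
Conditions: 9 (3 equiv), RuCl2(=CH-C6H4-2-O-i-Pr)(H2IMes) (second-generation Hoveyda–Grubbs catalyst, 5 mol %), 1,4-benzoquinone (10 mol %), CH2Cl2, 40 °C
Reagents that add atoms: none
Why: Olefin cross-metathesis of a terminal alkene that is slow to dimerise (allylic branching) with an excess of the electron-rich styrene 9 should give the E-styrene under thermodynamic control; the free diol is tolerated, benzoquinone intercepts ruthenium hydrides that could shift the double bond across the doubly activated C3–H, and no stereocentre is involved.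

Step 5
Reactants: 10 (2S,3R,4E)-5-(3,4-dimethoxyphenyl)-3-(4-methoxyphenyl)pent-4-ene-1,2-diol
Product: 12 (3S,4R,5S)-5-[(R)-(3,4-dimethoxyphenyl)(hydroxy)methyl]-4-(4-methoxyphenyl)oxolan-3-ol (target CNP0350816.1), via epoxide 11 (not isolated)
Conditions: 1,2:4,5-di-O-isopropylidene-β-D-erythro-2,3-hexodiulo-2,6-pyranose (D-fructose-derived ketone, 0.3 equiv), KHSO5 (as 2KHSO5·KHSO4·K2SO4), K2CO3, Bu4NHSO4, MeCN–CH2(OMe)2–aq Na2B4O7 buffer (pH about 10.5), 0 °C; cold extraction; then KOt-Bu (0.2 equiv), THF, 0 °C to rt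
Reagents that add atoms: potassium peroxymonosulfate, [K+].[O-]S(=O)(=O)OO (the oxygen that becomes the C1' hydroxyl)
Why: Shi epoxidation followed by base-induced epoxy-alcohol cyclisation: the dioxirane of the D-fructose-derived ketone transfers oxygen to E-β-alkylstyrenes through a spiro transition state under reagent control and should give the (R,R)-epoxide 11, which already holds C1' in its final configuration, and the primary alkoxide then opens 11 at the non-benzylic carbon in a 5-exo-tet SN2 step with inversion, which makes O1–C5, sets C5 as S with the side chain cis to the C4 aryl and C3 hydroxyl groups, and keeps the electron-rich aryl epoxide under basic, non-ionising conditions.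

**Compound list**
1 | 4-methoxybenzaldehyde | COc1ccc(C=O)cc1 | starting material
2 | vinylmagnesium bromide | C=C[Mg]Br | starting material
3 | rac-1-(4-methoxyphenyl)prop-2-en-1-ol | C=CC(O)c1ccc(OC)cc1 | intermediate
4 | (tert-butyldimethylsilyloxy)acetaldehyde | CC(C)(C)[Si](C)(C)OCC=O | starting material
5 | (2R)-1-[(E)-2-(tert-butyldimethylsilyloxy)ethenyl]-2-{bis[3,5-bis(trifluoromethyl)phenyl][(trimethylsilyl)oxy]methyl}pyrrolidine, enamine of 4 (not isolated) | CC(C)(C)[Si](C)(C)O/C=C/N1CCC[C@@H]1C(O[Si](C)(C)C)(c1cc(cc(c1)C(F)(F)F)C(F)(F)F)c1cc(cc(c1)C(F)(F)F)C(F)(F)F | intermediate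
6 | (2S,3R)-2-[(tert-butyldimethylsilyl)oxy]-3-(4-methoxyphenyl)pent-4-enal (not isolated) | C=C[C@H](c1ccc(OC)cc1)[C@H](O[Si](C)(C)C(C)(C)C)C=O | intermediate
7 | (2S,3R)-2-[(tert-butyldimethylsilyl)oxy]-3-(4-methoxyphenyl)pent-4-en-1-ol | C=C[C@H](c1ccc(OC)cc1)[C@H](O[Si](C)(C)C(C)(C)C)CO | intermediate
8 | (2S,3R)-3-(4-methoxyphenyl)pent-4-ene-1,2-diol | C=C[C@H](c1ccc(OC)cc1)[C@H](O)CO | intermediate
9 | 3,4-dimethoxystyrene (4-ethenyl-1,2-dimethoxybenzene) | C=Cc1ccc(OC)c(OC)c1 | starting material
10 | (2S,3R,4E)-5-(3,4-dimethoxyphenyl)-3-(4-methoxyphenyl)pent-4-ene-1,2-diol | COc1ccc(/C=C/[C@H](c2ccc(OC)cc2)[C@H](O)CO)cc1OC | intermediate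
11 | (2S,3R)-3-[(2R,3R)-3-(3,4-dimethoxyphenyl)oxiran-2-yl]-3-(4-methoxyphenyl)propane-1,2-diol (not isolated) | COc1ccc([C@H]2O[C@@H]2[C@H](c2ccc(OC)cc2)[C@H](O)CO)cc1OC | intermediate
12 | (3S,4R,5S)-5-[(R)-(3,4-dimethoxyphenyl)(hydroxy)methyl]-4-(4-methoxyphenyl)oxolan-3-ol | COc1ccc([C@H]2[C@@H]([C@H](O)c3ccc(OC)c(OC)c3)OC[C@H]2O)cc1 | target

Total step count: 5. Longest linear sequence: 5 steps (1 → 3 → 7 → 8 → 10 → 12).

**Steps most likely to fail**

Step 5. The 3,4-dimethoxyphenyl epoxide may ionise at C1' in the aqueous oxidation medium and then be hydrolysed or attacked at the benzylic carbon by a hydroxyl (endo closure) before the 5-exo closure can take place. The fallback carries the arene through the epoxide stage as an electron-poor aryl sulfonate and sets out from 8. 2-Methoxy-4-vinylphenyl 4-methylbenzenesulfonate F1 (from commercial 2-methoxy-4-vinylphenol and TsCl, Et3N) would be joined to 8 by cross-metathesis as in step 4 to give 4-[(1E,3R,4S)-4,5-dihydroxy-3-(4-methoxyphenyl)pent-1-en-1-yl]-2-methoxyphenyl 4-methylbenzenesulfonate F2. Epoxidation as in step 5 should give the epoxide 4-{(2R,3R)-3-[(1R,2S)-2,3-dihydroxy-1-(4-methoxyphenyl)propyl]oxiran-2-yl}-2-methoxyphenyl 4-methylbenzenesulfonate F3, whose sulfonyloxy group does not support a benzylic cation. KOt-Bu would close it to 4-{(R)-hydroxy[(2S,3R,4S)-4-hydroxy-3-(4-methoxyphenyl)oxolan-2-yl]methyl}-2-methoxyphenyl 4-methylbenzenesulfonate F4. Mg in MeOH at rt would cleave the sulfonate to 4-{(R)-hydroxy[(2S,3R,4S)-4-hydroxy-3-(4-methoxyphenyl)oxolan-2-yl]methyl}-2-methoxyphenol F5, and MeI, K2CO3 in acetone would methylate the phenol only, which returns to the route at 12.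

Step 2. The acid promoter may ionise the electron-rich carbinol 3 without the iridium catalyst (loss of control at the aryl-bearing centre, linear product), or 6 may epimerise before it is reduced. The fallback forms the same bond through a closed transition state and sets out from 3. Borylation with B2pin2 and Pd(MeCN)4(BF4)2 (cat.) would give 2-[(2E)-3-(4-methoxyphenyl)prop-2-en-1-yl]-4,4,5,5-tetramethyl-1,3,2-dioxaborolane F6. Allylboration of 4 catalysed by 3,3'-bis(2,4,6-triisopropylphenyl)-1,1'-binaphthyl-2,2'-diyl hydrogen phosphate (the enantiomer that gives the 2S carbinol) should pass through a chair transition state, in which the E-boronate gives the anti isomer (2S,3R)-1-[(tert-butyldimethylsilyl)oxy]-3-(4-methoxyphenyl)pent-4-en-2-ol F7. Bu4NF then returns to the route at 8.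

Step 4. Ruthenium hydrides may move the terminal double bond into conjugation with the 4-methoxyphenyl ring, which destroys the aryl-bearing centre, or the homodimer of 9 may take over the catalyst. The fallback is a Heck–Matsuda arylation and sets out from 8: 3,4-dimethoxybenzenediazonium tetrafluoroborate F8 (from 3,4-dimethoxyaniline, NaNO2, HBF4) with Pd(OAc)2 (cat.) and NaOAc in MeCN at rt would add the aryl group to the terminal carbon, and β-hydride elimination towards the new benzylic position would give the E-styrene, which returns to the route at 10.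

**Further compounds**
F1 | step 5 | 2-methoxy-4-vinylphenyl 4-methylbenzenesulfonate | C=Cc1ccc(OS(=O)(=O)c2ccc(C)cc2)c(OC)c1
F2 | step 5 | 4-[(1E,3R,4S)-4,5-dihydroxy-3-(4-methoxyphenyl)pent-1-en-1-yl]-2-methoxyphenyl 4-methylbenzenesulfonate | COc1cc(/C=C/[C@H](c2ccc(OC)cc2)[C@H](O)CO)ccc1OS(=O)(=O)c1ccc(C)cc1
F3 | step 5 | 4-{(2R,3R)-3-[(1R,2S)-2,3-dihydroxy-1-(4-methoxyphenyl)propyl]oxiran-2-yl}-2-methoxyphenyl 4-methylbenzenesulfonate | COc1cc([C@H]2O[C@@H]2[C@H](c2ccc(OC)cc2)[C@H](O)CO)ccc1OS(=O)(=O)c1ccc(C)cc1
F4 | step 5 | 4-{(R)-hydroxy[(2S,3R,4S)-4-hydroxy-3-(4-methoxyphenyl)oxolan-2-yl]methyl}-2-methoxyphenyl 4-methylbenzenesulfonate | COc1ccc([C@H]2[C@@H]([C@H](O)c3ccc(OS(=O)(=O)c4ccc(C)cc4)c(OC)c3)OC[C@H]2O)cc1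
F5 | step 5 | 4-{(R)-hydroxy[(2S,3R,4S)-4-hydroxy-3-(4-methoxyphenyl)oxolan-2-yl]methyl}-2-methoxyphenol | COc1ccc([C@H]2[C@@H]([C@H](O)c3ccc(O)c(OC)c3)OC[C@H]2O)cc1
F6 | step 2 | 2-[(2E)-3-(4-methoxyphenyl)prop-2-en-1-yl]-4,4,5,5-tetramethyl-1,3,2-dioxaborolane | COc1ccc(/C=C/CB2OC(C)(C)C(C)(C)O2)cc1
F7 | step 2 | (2S,3R)-1-[(tert-butyldimethylsilyl)oxy]-3-(4-methoxyphenyl)pent-4-en-2-ol | C=C[C@H](c1ccc(OC)cc1)[C@H](O)CO[Si](C)(C)C(C)(C)C
F8 | step 4 | 3,4-dimethoxybenzenediazonium tetrafluoroborate | COc1ccc([N+]#N)cc1OC.F[B-](F)(F)F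
A1 | direct plan | tert-butyl{[(1S,2Z)-1-(3,4-dimethoxyphenyl)-3-(4-methoxyphenyl)prop-2-en-1-yl]oxy}dimethylsilane | COc1ccc(/C=C\[C@H](O[Si](C)(C)C(C)(C)C)c2ccc(OC)c(OC)c2)cc1
A2 | direct plan | (3R,4S)-4-[(S)-(tert-butyldimethylsilyloxy)(3,4-dimethoxyphenyl)methyl]-2,2-dichloro-3-(4-methoxyphenyl)cyclobutan-1-one | COc1ccc([C@H]2[C@@H]([C@H](O[Si](C)(C)C(C)(C)C)c3ccc(OC)c(OC)c3)C(=O)C2(Cl)Cl)cc1
A3 | direct plan | (4S,5S)-5-[(R)-(tert-butyldimethylsilyloxy)(3,4-dimethoxyphenyl)methyl]-3,3-dichloro-4-(4-methoxyphenyl)oxolan-2-one | COc1ccc([C@H]2[C@@H]([C@H](O[Si](C)(C)C(C)(C)C)c3ccc(OC)c(OC)c3)OC(=O)C2(Cl)Cl)cc1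
A4 | direct plan | (2S,3S)-2-[(R)-(tert-butyldimethylsilyloxy)(3,4-dimethoxyphenyl)methyl]-3-(4-methoxyphenyl)-2,3-dihydrofuran | COc1ccc([C@H]2[C@@H]([C@H](O[Si](C)(C)C(C)(C)C)c3ccc(OC)c(OC)c3)OC=C2)cc1
A5 | direct plan | (3R,4R,5S)-5-[(R)-(tert-butyldimethylsilyloxy)(3,4-dimethoxyphenyl)methyl]-4-(4-methoxyphenyl)oxolan-3-ol | COc1ccc([C@H]2[C@@H]([C@H](O[Si](C)(C)C(C)(C)C)c3ccc(OC)c(OC)c3)OC[C@@H]2O)cc1
A6 | direct plan | (4S,5S)-5-[(R)-(tert-butyldimethylsilyloxy)(3,4-dimethoxyphenyl)methyl]-4-(4-methoxyphenyl)oxolan-3-one | COc1ccc([C@H]2[C@@H]([C@H](O[Si](C)(C)C(C)(C)C)c3ccc(OC)c(OC)c3)OCC2=O)cc1
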